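(The data come from a simulation with constants of no real substance.)

I nearly carried the plateau of J in the larch run over as a percentage of the G charged, but this flask holds less E per G than larch did. The possible steps are G + E → Q, E + X → J, G ⇌ X and J ⇌ L, so I kept the books on E, the limiting reagent, which goes one for one with G by both routes that take it.

| setting | larch | birch | flask |
|---|---|---|---|
| G | 5 mM | 5 mM | 5.0 mM |
| E | 4.2 mM | 6.6 mM | 3.00 mM |
| remark | run made earlier | run made earlier |  |
| time |  |  | 5.0 min |

- larch (time / min: J / %, X / %): 0.333: 58, 12; 0.500: 45, 13; 0.667: 47, 13; 1.00: 41, 12; 1.50: 40, 9; 2.50: 41, 14; 4.00: 38, 11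
- birch (time / min: J / %, X / %): 0.200: 69, 0; 0.667: 53, 0; 1.00: 44, 0; 1.50: 42, 0; 2.50: 38, 2; 3.00: 43, 0; 4.00: 43, 0

(readings scatter by 2 percentage points)

- what may be going on: G + E -> Q; J <-> L; E + X -> J; G <-> X
- the reaction counts as stopped when no species that holds the G changes by six tenths of a point or more over the second half of the time

* at 5.0 min, what has stopped the reaction, if anything has (it is still moving / all of G has reacted / E has run out first / forward and back rates have come level)
* J at 5.0 min, in percent of the G charged
* X at 5.0 min, in percent of the G charged
* amount of J if the flask were left three thousand times as long, in percent of the G charged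

Larch kept X to its last reading and birch, with more E, read X at 0 % there, so I read 16.0 % of the G in larch as having no E partner. A molecule of E ends in J, L or Q. From 1.50 min on, larch gave my quantity w, the plateau of J per E charged where E is the limiting reagent: 0.472. In this flask E is 60.0 % of the G, so the first entry is J at 28.3 %, and the other 31.7 % goes to L and Q. The 40.0 % of G without a partner lies as G and X. Late larch readings put 70.8 % of such a remainder in X, which gives X at 28.3 %. The books close with the 3.00 mM of E, so I committed to E stopping the flask, with J at 28.3 % then and after long standing.

The forecast said E has run out first, with J 30 %, X 30 % and long-term J 30 %, a J above mine, on the ground that “With no E left, nothing further happens”.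

The flask gave E has run out first, with 0 % of its E left, J 26.5 %, X 29.2 % and long-term J 26.5 %.

    G + E → Q (k = 51.0 L mol⁻¹ s⁻¹)
    J ⇌ L (K = 1.10, k = 0.0220 s⁻¹)
    E + X → J (k = 6600 L mol⁻¹ s⁻¹)
    G ⇌ X (K = 2.70, k = 1.30 s⁻¹)

Here w came to 0.442. For the neighbour with 12 mM of G, my w gives 11.8 % of J, and that flask held 10.8 %. The run of this flask without the back reaction of X to G gave another ending, so that step is the main reason for the ending seen here: conversion of G stood at 89.2 % with the step and at 100 % without it.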